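**Retrosynthetic overview**
1. The (E,E)-phenyl-diene is installed last by Mizoroki–Heck on a terminal alkene, because a styryl diene would not survive the Co–H/photoredox step.
2. The tetrasubstituted THF ring (C–O bond at the quaternary C5) is closed by a photocatalytic Co–H Markovnikov 5-exo cycloetherification of a hydroxy-lactone carrying a 1,1-disubstituted alkene.
3. The cis-γ-lactone forms first, from a diol ester. The C-chain is attached by Ni cross-electrophile coupling of a vinyl bromide with 10-bromodec-1-ene.
4. The tertiary carbinol stereocentre comes from chelation-controlled indium Barbier 2-bromoallylation of an α-hydroxy methyl ketone. That ketone is made by Weinreb/MeMgBr from dimethyl L-malate, which supplies the C3a stereocentre.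

Assumptions: the α-ester of dimethyl malate is aminolysed selectively in Step 1, and the Step 6 diastereomer with the chain on the convex face is obtained as major or separable.

---

**Step 1**
Reactants: 1 (dimethyl (S)-malate), 2 (N,O-dimethylhydroxylamine hydrochloride)
Product: 3, methyl (3S)-3-hydroxy-4-[methoxy(methyl)amino]-4-oxobutanoate
Conditions: 2 (2.2 equiv), iPrMgCl (5 equiv), THF, −20 °C, 1 h
Reagents that add atoms: 2, MeNH(OMe)·HCl, SMILES CONC.Cl (adds the N(OMe)Me group)
Why: The magnesium alkoxide of the α-hydroxy ester activates the adjacent C1 ester for Weinreb amidation (iPrMgCl-mediated), and the stereocentre is untouched.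

**Step 2**
Reactants: 3, 4 (methylmagnesium bromide)
Product: 5, methyl (3S)-3-hydroxy-4-oxopentanoate
Conditions: 4 (3 equiv), THF, −40 → 0 °C; aq. NH4Cl quench
Reagents that add atoms: 4, MeMgBr, SMILES C[Mg]Br (adds CH3)
Why: Weinreb ketone synthesis; the chelated tetrahedral intermediate stops at the methyl ketone, and the first equivalent of Grignard just deprotonates the OH.

**Step 3**
Reactants: 5, 6 (2,3-dibromopropene)
Product: 7, methyl (3S,4S)-6-bromo-3,4-dihydroxy-4-methylhept-6-enoate
Conditions: 6 (2 equiv), In powder (2 equiv), THF/H2O 1:1, 25 °C
Reagents that add atoms: 6, C=C(Br)CBr (adds CH2=C(Br)CH2–); water, O (protonates the indium alkoxide)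
Why: In-mediated Barbier allylation of an α-hydroxy ketone is chelation-controlled, so the allylindium adds to the face of the ketone carrying the H on C3. This sets the tertiary carbinol as (S), giving the relative configuration needed for the cis-fused lactone/THF.

**Step 4**
Reactants: 7
Product: 8, (4S,5S)-5-(2-bromoallyl)-4-hydroxy-5-methyloxolan-2-one
Conditions: p-TsOH·H2O (10 mol%), toluene, 40 °C, 4 h
Reagents that add atoms: none
Why: Acid-catalysed γ-lactonisation (transesterification) of the tertiary alcohol onto the methyl ester, with loss of MeOH, closes the 5-ring with no change at either stereocentre.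

**Step 5**
Reactants: 8, 9 (10-bromodec-1-ene)
Product: 10, (4S,5S)-4-hydroxy-5-methyl-5-(2-methylidenedodec-11-en-1-yl)oxolan-2-one
Conditions: 9 (1.5 equiv), NiBr2·diglyme (10 mol%), dtbbpy (10 mol%), Zn (3 equiv), NaI (30 mol%), DMA, 40 °C
Reagents that add atoms: 9, C=CCCCCCCCCBr (adds the C10 alkenyl chain)
Why: Ni-catalysed cross-electrophile coupling of a vinyl bromide with a primary alkyl bromide is base-free, so the β-hydroxy lactone is not eliminated, and the alkene, OH and lactone are tolerated.

**Step 6**
Reactants: 10
Product: 11, (3aS,5S,6aS)-5-(dec-9-en-1-yl)-5,6a-dimethyltetrahydrofuro[3,2-b]furan-2(3H)-one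
Conditions: Ir(ppy)3 (1 mol%), Co(dmgH)2(py)Cl (5 mol%), 2,6-lutidinium triflate (20 mol%), MeCN (0.05 M), blue LEDs (455 nm), 25 °C, N2, 24 h
Reagents that add atoms: none (isomerisation; all catalysts and acid are regenerated)
Why: Proposed new method: a silane- and oxidant-free photochemical Co–H radical-polar-crossover Markovnikov hydroalkoxylation, built from two known systems (photoredox/cobaloxime Co–H generation, as in alkene isomerisation, and Co–H radical-polar-crossover hydroalkoxylation) and applied to a new substrate class.
- Excited Ir(ppy)3 reduces Co(III) to Co(I).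
- Protonation of Co(I) gives Co(III)–H.
- Co(III)–H transfers H• to the 1,1-disubstituted alkene, giving the tertiary radical. Any trisubstituted isomer formed funnels to the same radical.
- Ir(IV) oxidises the radical to the tertiary cation, and the tethered C3a–OH traps it 5-exo to form the tetrasubstituted THF.
- The H+ is regenerated, so the reaction is net redox-neutral.
- The terminal alkene is unreactive because a secondary radical is not oxidised to a cation.
- The cis-fused lactone biases the cation capture so that the larger chain sits on the convex face, which sets C5 as (S) (substrate control, no chiral catalyst).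

**Step 7**
Reactants: 11, 12 ((E)-β-bromostyrene)
Product: 13, plakortone P, (3aS,5S,6aS)-5,6a-dimethyl-5-[(9E,11E)-12-phenyldodeca-9,11-dien-1-yl]tetrahydrofuro[3,2-b]furan-2(3H)-one
Conditions: 12 (1.5 equiv), Pd(OAc)2 (5 mol%), nBu4NCl (1 equiv), NaHCO3 (2.5 equiv), DMF, 80 °C
Reagents that add atoms: 12, Br/C=C/c1ccccc1 (adds the styryl unit)
Why: Jeffery-type Mizoroki–Heck coupling of the terminal alkene with a (E)-vinyl bromide gives the linear (E,E)-1,3-diene with retention of vinyl geometry, under mild bicarbonate that leaves the lactone and ether intact.

**Self-check of the plan against the target**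
- The target is a cis-fused furo[3,2-b]furan-2-one. The angular methyl and H point to the convex face, the chain is on the convex face, and the C5 methyl is on the concave face.
- The chain is (CH2)8–CH=CH–CH=CH–Ph (E,E).
- The stereocentres are 3aS (from malate), 6aS (chelation control in Step 3) and 5S (Step 6).
- Every step conserves atoms: 7 is C9H15BrO4, 8 is C8H11BrO3, 10 is C18H30O3, 11 is C18H30O3, and 13 is C26H36O3.

---

**Compound list**

| No. | Name | SMILES | Role |
|---|---|---|---|
| 1 | dimethyl (S)-malate | COC(=O)[C@@H](O)CC(=O)OC | starting material |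
| 2 | N,O-dimethylhydroxylamine hydrochloride | CONC.Cl | starting material |
| 3 | Weinreb amide of malate (C1), methyl ester at C4 | CON(C)C(=O)[C@@H](O)CC(=O)OC | intermediate |
| 4 | methylmagnesium bromide | C[Mg]Br | starting material |
| 5 | methyl (S)-3-hydroxy-4-oxopentanoate | CC(=O)[C@@H](O)CC(=O)OC | intermediate |
| 6 | 2,3-dibromopropene | C=C(Br)CBr | starting material |
| 7 | methyl (3S,4S)-6-bromo-3,4-dihydroxy-4-methylhept-6-enoate | C=C(Br)C[C@](C)(O)[C@@H](O)CC(=O)OC | intermediate |
| 8 | (4S,5S)-5-(2-bromoallyl)-4-hydroxy-5-methyloxolan-2-one | C=C(Br)C[C@]1(C)OC(=O)C[C@@H]1O | intermediate |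
| 9 | 10-bromodec-1-ene | C=CCCCCCCCCBr | starting material |
| 10 | (4S,5S)-4-hydroxy-5-methyl-5-(2-methylidenedodec-11-en-1-yl)oxolan-2-one | C=C(CCCCCCCCC=C)C[C@]1(C)OC(=O)C[C@@H]1O | intermediate |
| 11 | (3aS,5S,6aS)-5-(dec-9-en-1-yl)-5,6a-dimethyltetrahydrofuro[3,2-b]furan-2(3H)-one | C[C@]1(CCCCCCCCC=C)C[C@]2(C)OC(=O)C[C@@H]2O1 | intermediate |
| 12 | (E)-β-bromostyrene | Br/C=C/c1ccccc1 | starting material |
| 13 | plakortone P | C[C@]1(CCCCCCCC/C=C/C=C/c2ccccc2)C[C@]2(C)OC(=O)C[C@@H]2O1 | target |

---

**Total steps:** 7. **Longest linear sequence:** 7, from dimethyl (S)-malate.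

**Three steps most likely to fail**
1. **Step 6 (proposed new photochemical cycloetherification).**
   - Risks: the diastereoselectivity at C5 may be modest, and Co–H could touch the terminal alkene.
   - Fallback: cationic Markovnikov 5-exo hydroalkoxylation of 10 with Hg(OTf)2 (cat.) or Au(I)/AgOTf, a two-electron ionic mechanism, followed by HPLC separation of the C5 epimers. The undesired epimer can be recycled by acid-mediated reversible ring-opening.
2. **Step 1 (regioselective Weinreb amidation at the α-ester, with Step 2 riding on it).**
   - Risk: C4 amidation, or MeMgBr attack on the C4 methyl ester.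
   - Fallback: use the commercial malic acid acetonide-dioxolanone acid. Add MeMgBr to the dioxolanone carbonyl, with the side-chain carboxylate masked as its salt, to release the α-hydroxy methyl ketone acid. Then esterify with TMSCHN2 to give 5.
3. **Step 3 (chelation-controlled Barbier allylation).**
   - Risk: low dr, because the free OH and the β-ester compete for chelation.
   - Fallback: protect the hydroxyl of 5 as the PMB ether, carry out the allylation with MgBr2·OEt2-promoted 2-bromoallylzinc addition under rigid chelation, and remove PMB with DDQ before lactonisation. The wrong diastereomer cannot close the cis-fused bicycle in Step 6 and is removed by chromatography.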